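Ring A of the coumarin carries oxygen on C5, C7 and C8a in an all-meta array, with the C4 chain on C4a ortho to O1. That pattern is cut back to a 3-methoxy-4-alkylcyclobutenone and an alkoxyethyne: one Danheiser benzannulation should form C8–C8a, C6–C7 and C4a–C8a, placing every ring A substituent without differentiating a phloroglucinol, and the new C8a phenol then closes ring B on the side-chain ester (O1–C2). The precursor is a cyclobutenone whose sp3 ring carbon bears the CH2–CH(aryl)CO2Me chain. The ynol ether carries 1-adamantyl, because benzyl ynol ethers rearrange and alkyl ones with β-hydrogens fragment below the temperature the cyclobutenone needs.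

Key step: step 10

Remarks on the chemistry: coumarin atoms are numbered O1 to C8a and chroman atoms carry primes. The stereocentres of the intermediates (C3, and the sp3 carbon of the cyclobutenone) are formed without control and are destroyed in steps 10 and 11; the target is achiral. Compounds 1, 2, 7, 10, 16 and 17 are taken as commercial.

Step 1
Reactants: 1 2,4-dihydroxyacetophenone; 2 3-methylbut-2-enal
Product: 3 1-(5-hydroxy-2,2-dimethyl-2H-chromen-6-yl)ethan-1-one
Conditions: pyridine, 140 °C (sealed tube)
Reagents that add atoms: none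
Why: Knoevenagel-type condensation of the enal at the ring carbon between the two oxygens followed by oxa-6π electrocyclisation should give the angular 2H-chromene, the free 4-OH closing the pyran while the 2-OH stays hydrogen-bonded to the acetyl group.

Step 2
Reactants: 3 1-(5-hydroxy-2,2-dimethyl-2H-chromen-6-yl)ethan-1-one
Product: 4 1-(5-methoxy-2,2-dimethyl-2H-chromen-6-yl)ethan-1-one
Conditions: MeI, K2CO3, DMF, 50 °C
Reagents that add atoms: iodomethane, CI
Why: Williamson ether synthesis on the only phenol, with carbonate in DMF strong enough to break the chelate to the acetyl group.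

Step 3
Reactants: 4 1-(5-methoxy-2,2-dimethyl-2H-chromen-6-yl)ethan-1-one
Product: 5 1-(5-methoxy-2,2-dimethylchroman-6-yl)ethan-1-one
Conditions: H2 (1 atm), 10% Pd/C, EtOAc, rt
Reagents that add atoms: none
Why: Catalytic hydrogenation of the styrene-type C3'=C4' alkene, which the aryl ketone and the ethers should survive at atmospheric pressure; it is placed here because the oxidant of step 4 would attack the chromene alkene.

Step 4
Reactants: 5 1-(5-methoxy-2,2-dimethylchroman-6-yl)ethan-1-one
Product: 6 methyl 2-(5-methoxy-2,2-dimethylchroman-6-yl)acetate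
Conditions: PhI(OAc)2, H2SO4, HC(OMe)3, rt → 60 °C
Reagents that add atoms: trimethyl orthoformate, COC(OC)OC
Why: Oxidative 1,2-aryl migration of an aryl methyl ketone to the arylacetate with a trivalent iodine reagent under ketalising conditions, favoured here because the migrating ring is electron-rich (ortho methoxy, para ring oxygen).

Step 5
Reactants: 6 methyl 2-(5-methoxy-2,2-dimethylchroman-6-yl)acetate; 7 benzyl acrylate
Product: 8 5-benzyl 1-methyl 2-(5-methoxy-2,2-dimethylchroman-6-yl)pentanedioate (racemic)
Conditions: LiN(iPr)2, THF, −78 °C; then 7, −78 °C; AcOH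
Reagents that add atoms: none
Why: Michael addition of the lithium ester enolate to the acrylate at low temperature should give the mono-adduct; the new stereocentre (later C3) is formed racemic and is removed in step 11.

Step 6
Reactants: 8 5-benzyl 1-methyl 2-(5-methoxy-2,2-dimethylchroman-6-yl)pentanedioate
Product: 9 5-methoxy-4-(5-methoxy-2,2-dimethylchroman-6-yl)-5-oxopentanoic acid (racemic)
Conditions: H2 (1 atm), 10% Pd/C, EtOAc, rt
Reagents that add atoms: none
Why: Hydrogenolysis of the benzyl ester frees only the distal carboxyl under neutral conditions, so no carbocation is generated next to the electron-rich ring and the methyl ester is untouched.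

Step 7
Reactants: 10 chloroacetaldehyde dimethyl acetal
Product: 12 methoxyethyne, via sodium acetylide 11 (not isolated)
Conditions: NaNH2 (3 equiv), liquid NH3, −33 °C; NH3 evaporated; cold saturated aqueous NaCl, −70 °C → rt, distilled into a −78 °C trap
Reagents that add atoms: none
Why: Twofold base-induced β-elimination (HCl, then methanol) gives the ynol ether as its sodium acetylide, which is protonated and distilled (bp about 23 °C).

Step 8
Reactants: 9 5-methoxy-4-(5-methoxy-2,2-dimethylchroman-6-yl)-5-oxopentanoic acid; 12 methoxyethyne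
Product: 15 methyl 3-(2-methoxy-4-oxocyclobut-2-en-1-yl)-2-(5-methoxy-2,2-dimethylchroman-6-yl)propanoate (mixture of diastereomers), via acid chloride 13 (not isolated), via ketene 14 (not isolated)
Conditions: (COCl)2, DMF (cat.), CH2Cl2, 0 °C → rt, evaporation; then 12 (4 equiv), Et3N, Et2O, 0 °C → rt (closed vessel)
Reagents that add atoms: none
Why: Dehydrochlorination of 13 gives aldoketene 14, which undergoes a ketene–ynol ether (2+2) cycloaddition in which the nucleophilic CH terminus of 12 bonds to the ketene carbonyl carbon, so methoxy lands on C3 and the chain on C4 of the cyclobutenone; the new ring stereocentre is uncontrolled and is destroyed in step 10.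

Step 9
Reactants: 16 1-adamantanol; 17 trichloroethylene
Product: 20 1-(ethynyloxy)adamantane, via dichlorovinyl ether 18 (not isolated), via lithium acetylide 19 (not isolated)
Conditions: KH, THF, 0 °C → rt; 17, rt; then n-BuLi (2.4 equiv), −78 → −40 °C; saturated aqueous NH4Cl, −78 °C
Reagents that add atoms: none
Why: Net substitution of the potassium tert-alkoxide on trichloroethylene gives the (E)-1,2-dichlorovinyl ether, which n-BuLi converts by β-elimination and chlorine–lithium exchange into the alkoxyacetylide that is protonated on quench, a sequence established for tertiary alkoxides.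

Step 10
Reactants: 15 methyl 3-(2-methoxy-4-oxocyclobut-2-en-1-yl)-2-(5-methoxy-2,2-dimethylchroman-6-yl)propanoate; 20 1-(ethynyloxy)adamantane
Product: 25 7-(1-adamantyloxy)-5-methoxy-3-(5-methoxy-2,2-dimethylchroman-6-yl)chroman-2-one (racemic), via vinylketene 21 (not isolated), via vinylcyclobutenone 22 (not isolated), via dienylketene 23 (not isolated), via hydroxy ester 24 (not isolated)
Conditions: 20 (2 equiv), toluene, 100 °C (argon); then DBU (0.3 equiv), 110 °C, methanol removed as its toluene azeotrope
Reagents that add atoms: none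
Why: Thermal 4π ring opening of 15 (the chain turning outward) gives vinylketene 21, whose ketene C=C adds the ynol ether in a (2+2) cycloaddition (C8–C8a and C6–C7) to give 22; a second 4π opening gives dienylketene 23, which closes ring A by 6π electrocyclisation (C4a–C8a) and enolises to phenol 24. The closest known reaction type is the Danheiser benzannulation of cyclobutenones with alkoxy- or siloxyalkynes to give resorcinol monoethers. Ring B is then closed by 6-exo-trig lactonisation of the C8a phenoxide on the methyl ester (O1–C2), held back until the DBU stage so that no methanol is present while ketenes are in solution. No new stereocentre is created: the sp3 carbon of the cyclobutenone becomes aromatic C4a and C3 stays racemic until step 11. The regiochemistry needed (adamantyloxy at C7, meta to both other oxygens) is secured by the polarisation of the partners, since the nucleophilic CH terminus of 20 bonds to the electrophilic ketene carbonyl carbon. The 1-adamantyl group should let the ynol ether survive 100 °C, because it has no allyl or benzyl π system for a (3,3) shift and its retro-ene fragmentation would need a bridgehead alkene.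

Step 11
Reactants: 25 7-(1-adamantyloxy)-5-methoxy-3-(5-methoxy-2,2-dimethylchroman-6-yl)chroman-2-one
Product: 27 7-(1-adamantyloxy)-5-methoxy-3-(5-methoxy-2,2-dimethylchroman-6-yl)-2H-chromen-2-one, via selenide 26 (not isolated)
Conditions: LiN(SiMe3)2, THF, −78 °C; PhSeBr, −78 °C; then AcOH, 30% H2O2, 0 °C → rt
Reagents that add atoms: none
Why: α-Selenenylation of the lactone enolate at C3 followed by oxidative syn-elimination of selenide 26, for which only the C4 hydrogens are available, should give the C3=C4 alkene and erase the C3 stereocentre; an enolate-based method is chosen because hydride-abstracting oxidants could also attack the benzylic C4' of the chroman.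

Step 12
Reactants: 27 7-(1-adamantyloxy)-5-methoxy-3-(5-methoxy-2,2-dimethylchroman-6-yl)-2H-chromen-2-one
Product: 28 7-hydroxy-5-methoxy-3-(5-methoxy-2,2-dimethylchroman-6-yl)-2H-chromen-2-one (CNP0139207.0)
Conditions: TFA/CH2Cl2 (1:1), thioanisole (5 equiv), 0 °C → rt; aqueous NaHCO3
Reagents that add atoms: none
Why: Acidolysis of the tert-alkyl aryl ether by ionisation to the 1-adamantyl cation, which thioanisole intercepts before it can alkylate the electron-rich rings; the aryl methyl ethers and the lactone are inert to TFA and the chroman ether can only reopen reversibly.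

Compound list
1 | 2,4-dihydroxyacetophenone | CC(=O)c1ccc(O)cc1O | starting material
2 | 3-methylbut-2-enal | CC(C)=CC=O | starting material
3 | 1-(5-hydroxy-2,2-dimethyl-2H-chromen-6-yl)ethan-1-one | CC(=O)c1ccc2OC(C)(C)C=Cc2c1O | intermediate
4 | 1-(5-methoxy-2,2-dimethyl-2H-chromen-6-yl)ethan-1-one | CC(=O)c1ccc2OC(C)(C)C=Cc2c1OC | intermediate
5 | 1-(5-methoxy-2,2-dimethylchroman-6-yl)ethan-1-one | CC(=O)c1ccc2OC(C)(C)CCc2c1OC | intermediate
6 | methyl 2-(5-methoxy-2,2-dimethylchroman-6-yl)acetate | COC(=O)Cc1ccc2OC(C)(C)CCc2c1OC | intermediate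
7 | benzyl acrylate | C=CC(=O)OCc1ccccc1 | starting material
8 | 5-benzyl 1-methyl 2-(5-methoxy-2,2-dimethylchroman-6-yl)pentanedioate (racemic) | COC(=O)C(CCC(=O)OCc1ccccc1)c1ccc2OC(C)(C)CCc2c1OC | intermediate
9 | 5-methoxy-4-(5-methoxy-2,2-dimethylchroman-6-yl)-5-oxopentanoic acid (racemic) | COC(=O)C(CCC(=O)O)c1ccc2OC(C)(C)CCc2c1OC | intermediate
10 | chloroacetaldehyde dimethyl acetal (2-chloro-1,1-dimethoxyethane) | COC(CCl)OC | starting material
11 | sodium methoxyacetylide (formed in the flask) | [Na+].[C-]#COC | intermediate
12 | methoxyethyne | C#COC | intermediate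
13 | methyl 5-chloro-2-(5-methoxy-2,2-dimethylchroman-6-yl)-5-oxopentanoate (acid chloride, formed in the flask, racemic) | COC(=O)C(CCC(=O)Cl)c1ccc2OC(C)(C)CCc2c1OC | intermediate
14 | methyl 2-(5-methoxy-2,2-dimethylchroman-6-yl)-5-oxopent-4-enoate (ketene, formed in the flask, racemic) | COC(=O)C(CC=C=O)c1ccc2OC(C)(C)CCc2c1OC | intermediate
15 | methyl 3-(2-methoxy-4-oxocyclobut-2-en-1-yl)-2-(5-methoxy-2,2-dimethylchroman-6-yl)propanoate (mixture of diastereomers) | COC1=CC(=O)C1CC(C(=O)OC)c1ccc2OC(C)(C)CCc2c1OC | intermediate
16 | 1-adamantanol | OC12CC3CC(CC(C3)C1)C2 | starting material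
17 | trichloroethylene | ClC=C(Cl)Cl | starting material
18 | (E)-1-[(1,2-dichloroethenyl)oxy]adamantane (formed in the flask) | Cl/C=C(/Cl)OC12CC3CC(CC(C3)C1)C2 | intermediate
19 | lithium 2-(1-adamantyloxy)ethynide (formed in the flask) | [Li]C#COC12CC3CC(CC(C3)C1)C2 | intermediate
20 | 1-(ethynyloxy)adamantane | C#COC12CC3CC(CC(C3)C1)C2 | intermediate
21 | methyl (4Z)-5-methoxy-2-(5-methoxy-2,2-dimethylchroman-6-yl)-7-oxohepta-4,6-dienoate (vinylketene, formed in the flask, racemic) | O=C=C/C(OC)=C/CC(C(=O)OC)c1ccc2OC(C)(C)CCc2c1OC | intermediate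
22 | methyl (4Z)-5-[2-(1-adamantyloxy)-4-oxocyclobut-2-en-1-yl]-5-methoxy-2-(5-methoxy-2,2-dimethylchroman-6-yl)pent-4-enoate (formed in the flask, mixture of diastereomers) | O=C1C=C(OC23CC4CC(CC(C4)C2)C3)C1/C(OC)=C/CC(C(=O)OC)c1ccc2OC(C)(C)CCc2c1OC | intermediate
23 | methyl (4Z,6E)-7-(1-adamantyloxy)-5-methoxy-2-(5-methoxy-2,2-dimethylchroman-6-yl)-9-oxonona-4,6,8-trienoate (dienylketene, formed in the flask, racemic) | O=C=C/C(OC12CC3CC(CC(C3)C1)C2)=C\C(OC)=C\CC(C(=O)OC)c1ccc2OC(C)(C)CCc2c1OC | intermediate
24 | methyl 3-[4-(1-adamantyloxy)-2-hydroxy-6-methoxyphenyl]-2-(5-methoxy-2,2-dimethylchroman-6-yl)propanoate (formed in the flask, racemic) | COC(=O)C(Cc1c(O)cc(OC23CC4CC(CC(C4)C2)C3)cc1OC)c1ccc2OC(C)(C)CCc2c1OC | intermediate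
25 | 7-(1-adamantyloxy)-5-methoxy-3-(5-methoxy-2,2-dimethylchroman-6-yl)chroman-2-one (racemic) | O=C1Oc2cc(OC34CC5CC(CC(C5)C3)C4)cc(OC)c2CC1c1ccc2OC(C)(C)CCc2c1OC | intermediate
26 | 7-(1-adamantyloxy)-5-methoxy-3-(5-methoxy-2,2-dimethylchroman-6-yl)-3-(phenylselanyl)chroman-2-one (formed in the flask, racemic) | O=C1Oc2cc(OC34CC5CC(CC(C5)C3)C4)cc(OC)c2CC1([Se]c1ccccc1)c1ccc2OC(C)(C)CCc2c1OC | intermediate
27 | 7-(1-adamantyloxy)-5-methoxy-3-(5-methoxy-2,2-dimethylchroman-6-yl)-2H-chromen-2-one | O=c1oc2cc(OC34CC5CC(CC(C5)C3)C4)cc(OC)c2cc1-c1ccc2OC(C)(C)CCc2c1OC | intermediate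
28 | 7-hydroxy-5-methoxy-3-(5-methoxy-2,2-dimethylchroman-6-yl)-2H-chromen-2-one (CNP0139207.0) | COc1c(-c2cc3c(OC)cc(O)cc3oc2=O)ccc2c1CCC(C)(C)O2 | target

Total step count: 12 (ten in the main line, two reagent preparations, steps 7 and 9).
Longest linear sequence: 10 steps (1, 2, 3, 4, 5, 6, 8, 10, 11, 12).

Steps most likely to fail

Step 10. The vinylogous-ester stabilisation of 15 may make its 4π opening so slow that thermal decay of 15, or interception of ketenes 21 and 23 by the phenolic product, outruns the annulation. The fallback abandons the benzannulation and builds the coumarin at its final oxidation level by a Perkin condensation. It sets out from 6, which is saponified (LiOH, THF/H2O) to 2-(5-methoxy-2,2-dimethylchroman-6-yl)acetic acid F1. Heating F1 with commercial 2,4-dihydroxy-6-methoxybenzaldehyde (O=Cc1c(O)cc(O)cc1OC) in Ac2O/Et3N at 110 °C should give 5-methoxy-3-(5-methoxy-2,2-dimethylchroman-6-yl)-2-oxo-2H-chromen-7-yl acetate F2, the ortho hydroxyl forming the lactone and the para hydroxyl being acetylated. Methanolysis of the acetate (K2CO3, MeOH, rt) comes back to the route at 28.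

Step 8. The aldoketene 14 may dimerise, or the amine hydrochloride may consume the volatile ynol ether, faster than the cycloaddition proceeds. The fallback generates the same ketene under neutral, salt-free conditions by a photochemical Wolff rearrangement. It sets out from 6, whose lithium enolate (LiN(iPr)2, THF, −78 °C) is alkylated with benzyl bromoacetate to give 4-benzyl 1-methyl 2-(5-methoxy-2,2-dimethylchroman-6-yl)butanedioate F3. Hydrogenolysis (H2, Pd/C, EtOAc) gives 4-methoxy-3-(5-methoxy-2,2-dimethylchroman-6-yl)-4-oxobutanoic acid F4. Oxalyl chloride gives methyl 4-chloro-2-(5-methoxy-2,2-dimethylchroman-6-yl)-4-oxobutanoate F5, and excess diazomethane (Et2O, 0 °C) gives methyl 5-diazo-2-(5-methoxy-2,2-dimethylchroman-6-yl)-4-oxopentanoate F6. Irradiation of F6 (Pyrex-filtered mercury lamp, CH2Cl2, 0 °C) in the presence of 12 should release ketene 14 and so come back to the route at 15.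

Step 4. The ketone may be α-methoxylated without aryl migration, or the electron-rich ring may be oxidised by the iodine reagent. The fallback replaces the aryl shift by a Willgerodt–Kindler reaction, which needs neither an oxidant nor a migrating ring. It sets out from 5, which with S8 and morpholine at 130 °C should give 2-(5-methoxy-2,2-dimethylchroman-6-yl)-1-(morpholin-4-yl)ethane-1-thione F7. Hydrolysis (KOH, aqueous EtOH, reflux, then acid) gives the same 2-(5-methoxy-2,2-dimethylchroman-6-yl)acetic acid F1 as above, and Fischer esterification (MeOH, H2SO4 cat., reflux) comes back to the route at 6.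

Further compounds
F1 | step 10 | 2-(5-methoxy-2,2-dimethylchroman-6-yl)acetic acid | OC(=O)Cc1ccc2OC(C)(C)CCc2c1OC
F2 | step 10 | 5-methoxy-3-(5-methoxy-2,2-dimethylchroman-6-yl)-2-oxo-2H-chromen-7-yl acetate | CC(=O)Oc1cc(OC)c2cc(-c3ccc4OC(C)(C)CCc4c3OC)c(=O)oc2c1
F3 | step 8 | 4-benzyl 1-methyl 2-(5-methoxy-2,2-dimethylchroman-6-yl)butanedioate (racemic) | COC(=O)C(CC(=O)OCc1ccccc1)c1ccc2OC(C)(C)CCc2c1OC
F4 | step 8 | 4-methoxy-3-(5-methoxy-2,2-dimethylchroman-6-yl)-4-oxobutanoic acid (racemic) | COC(=O)C(CC(=O)O)c1ccc2OC(C)(C)CCc2c1OC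
F5 | step 8 | methyl 4-chloro-2-(5-methoxy-2,2-dimethylchroman-6-yl)-4-oxobutanoate (racemic) | COC(=O)C(CC(=O)Cl)c1ccc2OC(C)(C)CCc2c1OC
F6 | step 8 | methyl 5-diazo-2-(5-methoxy-2,2-dimethylchroman-6-yl)-4-oxopentanoate (racemic) | COC(=O)C(CC(=O)C=[N+]=[N-])c1ccc2OC(C)(C)CCc2c1OC
F7 | step 4 | 2-(5-methoxy-2,2-dimethylchroman-6-yl)-1-(morpholin-4-yl)ethane-1-thione | S=C(Cc1ccc2OC(C)(C)CCc2c1OC)N1CCOCC1
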